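## The problem

The target **28** is an achiral bibenzyl. Ring A (3-hydroxy-5-methoxyphenyl) and ring B are joined by a CH2CH2 bridge, and ring B also carries two 4-hydroxybenzyl groups. Ring B is 1,2,3,4-tetrasubstituted: with the bridge carbon as B1, the benzyl groups sit at B2 and B6 and the hydroxyl at B5, so that B5, B6, B1 and B2 form an unbroken row and B1 and B6 are flanked on both sides. There is no stereocentre, so the task is purely regiochemical: four different substituents in a fixed order on one benzene ring, with C–C bonds at two crowded positions. Four phenols must be carried masked and released at the end without touching the single methyl ether on ring A. This excludes Lewis-acidic ether cleavage and points to benzyl ethers and a closing hydrogenolysis. The electron-rich rings would also make late electrophilic or oxidative steps unselective. The benzylic CH2 groups and the bridge are robust and can be carried as ketone or halide precursors. The feature that opens a short route is the contiguous triad B5–O, B6–C(benzyl), B1–C(bridge): it is the pattern left when a 3-alkoxybenzyne inserts into the ketone–CH2 bond of an aroylacetic ester, the aroyl carbon ending next to the oxygen. The remaining position B2 is para to that oxygen and can be reached afterwards by halogenation and cross-coupling.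

## Retrosynthesis

**28 from 25.** The last operation removes only oxygen functions: the four O–CH2Ph bonds and the carbonyl oxygen at the bridge carbon next to ring A. Precursor **25** already holds the whole carbon skeleton. Carrying the bridge as a ketone is preferred to a stilbene, which would need an aldehyde or phosphonium group at the crowded B1 position. The forward step must cleave four benzyl ethers and take one aryl ketone to CH2 without touching the methyl ether or the rings.

**25 from 20 and 23.** The bond between ring A and the bridge carbonyl is cut. Cutting the central CH2–CH2 bond instead would pair a benzylic nucleophile with a benzylic halide next to two ortho substituents, and cutting B1–CH2 would demand a coupling at the most hindered ring carbon. The chosen cut leaves ring B with a two-carbon acyl side chain, which the key step supplies directly. Weinreb amide **20** comes from ester **19**; Grignard reagent **23** comes from bromide **22**, the benzyl ether of commercial phenol **21**. The forward reaction must add once, without enolising the arylacetamide, and **20** must contain no second electrophilic carbonyl.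

**19 from 16 and 18.** The B2–CH2 bond is cut and assigned to a Negishi coupling of aryl bromide **16** with benzylzinc chloride **18**, made from chloride **17**. A Friedel–Crafts benzylation would have no regiocontrol among four electron-rich rings. A base-mediated coupling would expose the acidic arylacetate CH2. The organozinc needs no base and tolerates the ester.

**16 from 14 from 13.** Two functional-group changes on ring B: the B6 benzylic CH2 is traced back to the diaryl ketone and the B2 bromine to hydrogen. The order matters. Bromination is done on **13**, while the ketone still deactivates the 4-(benzyloxy)phenyl ring, so that the position para to the B5 oxygen is the only strongly activated site. The ketone is then removed by ionic hydrogenation before any organometallic reagent is used, so that the later Grignard addition meets one carbonyl only and the final hydrogenation has one ketone to reduce. The forward steps need para-selective bromination and reduction of a hindered but cation-stabilised diaryl ketone beside an ester, an aryl bromide and benzyl ethers.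

**13 from 8 and 10 (key disconnection).** The B1–CH2 and B6–C(=O) bonds are cut together, which corresponds to insertion of the aryne from **8** into the ketone–CH2 bond of ketoester **10**. Building the same ortho-aroyl arylacetate by successive metalations or couplings at two adjacent hindered carbons would take more steps and need separate regiocontrol at each. Both precursors are simple one-ring compounds. The forward reaction must add the enolate carbon to the aryne carbon remote from the oxygen and must go on to C–C insertion and not stop at simple arylation.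

**8 from 1, and 10 from 9.** In **8** the C–Si and O–S bonds are cut. Phenol **1** is converted to carbamate **2**, silylated at the carbon between the two oxygens to give **6**, and the carbamate is exchanged for the triflate. In **10** the CH2–CO2Me bond is cut, which is a C-methoxycarbonylation of acetophenone **9**.

## Roads not taken

**Alternative 1:** Traceless oxygen tether. The cut is the B6–CH(aryl) bond, made intramolecularly. The racemic alcohol A2 (ring A, the bridge carbinol, ring B with its B2 benzyl group and a free B5 phenol) condenses under acid with aldehyde A3 to an oxocarbenium ion. B6, ortho to the phenol, attacks it in an oxa-Pictet–Spengler closure to isochromanol A1, a diastereomer mixture of no consequence. Hydrogenolysis of both benzylic C–O bonds of the heterocycle and of the benzyl ethers would then give **28**.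
- Merits: the most hindered bond is formed last, intramolecularly and under mild acid. The tether oxygen leaves in the same final hydrogenation, so no separate deoxygenation is needed. In this respect it is better than the chosen plan, which spends step 7 on a redox adjustment.
- Weak points: A2 already contains a correctly substituted ring B, so the regiochemical problem is only moved into its synthesis. The acid step runs in the presence of ring A, whose positions between and beside the two oxygens are at least as nucleophilic as B6 and can capture the oxocarbenium ion intermolecularly. The last C–O bond to break is benzylic only to ring A, the same slow hydrogenolysis that the chosen route meets at **27**.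
- Comparison: the chosen plan makes the O/C/C triad in one intermolecular step from two one-ring compounds, with the orientation fixed by the aryne and no competing nucleophilic arene present.

**Alternative 2:** Two-directional benzylic Suzuki coupling. Both CH2–aryl bonds of the benzyl groups are cut. Bis(bromomethyl) aryl pivalate A5 couples twice with boronic acid A6 under zerovalent palladium and a phosphate base to give A4. The ring bromide at B1 survives because it lies between two ortho substituents and benzylic C–Br bonds add to palladium faster. The bridge would then be attached at B1 and the protecting groups removed.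
- Merits: one boronic acid serves both arms, no carbonyl has to be removed, and the sequence after A5 is short. Where A5 is at hand, this road is shorter and more convergent than the chosen one.
- Weak points: the arene underlying A5 has bromine between the two benzylic carbons and meta to oxygen, a pattern that direct halogenation of the corresponding dimethylphenol does not deliver, so the ring-B problem returns in making A5. The twofold radical bromination must avoid over-bromination. After the coupling, the bridge must be attached by oxidative addition at a bromide flanked by two benzyl groups, the hardest cross-coupling site in the molecule.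
- Comparison: in the chosen plan the bridge carbons arrive with the key step as a CH2CO2Me group, so no coupling at the doubly ortho-substituted B1 is needed, and the substituent order follows from commercial materials.

**Alternative 3:** Vinylboronate linchpin. Both bridge bonds, B1–CH and CH2–A1, are cut. The aryllithium from bromide A8 adds to vinylboronate A9. A palladium catalyst bearing a bis(phosphino)ferrocene ligand then couples the ate complex with ring A triflate A10 through a 1,2-aryl shift from boron to carbon, giving racemic boronate A7. Protodeboronation and debenzylation would follow.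
- Merits: a three-component step that forms both bridge bonds at once and keeps the ring A and ring B fragments independent. The bridge is built in fewer steps than by steps 9, 11 and 12 of the chosen route, and without carbonyl chemistry.
- Weak points: the migrating group is a 2,6-dibenzylated aryl, so both ate formation and the shift occur at a very hindered carbon. Bromine–lithium exchange is carried out beside two doubly benzylic CH2 groups and three benzyl ethers, which invites deprotonation. The step creates an unwanted boron-bearing stereocentre that costs an extra step to erase. A8 presupposes the full 1,2,3,4 pattern of ring B, which is exactly what has to be solved.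
- Comparison: the chosen plan supplies that pattern from simple precursors and forms the hindered aryl–carbon bonds by well-known reaction types.

Key step: step 5

Remark: **28** has no stereocentre. Intermediates **12**, **15**, **24** and **27** are formed as racemates (**12** as a diastereomer mixture) and lose their stereocentres again, so no configuration is assigned.

## Route

Step 1
Reactants: 1 3-(benzyloxy)phenol
Product: 2 3-(benzyloxy)phenyl isopropylcarbamate
Conditions: iPrNCO, Et3N (cat.), CH2Cl2, rt
Reagents that add atoms: isopropyl isocyanate, CC(C)N=C=O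
Why: Base-catalysed addition of the phenol to the isocyanate (carbamoylation) gives an N–H carbamate, which is a strong ortho-directing group and can later be removed under mild base.

Step 2
Reactants: 2 3-(benzyloxy)phenyl isopropylcarbamate
Product: 6 3-(benzyloxy)-2-(trimethylsilyl)phenyl isopropylcarbamate, via N-silyl carbamate 3 (not isolated), via aryllithium 4 (not isolated), via N-silyl C-silyl carbamate 5 (not isolated)
Conditions: TBSOTf, TMEDA, Et2O, 0 °C to rt; n-BuLi, TMEDA, −78 °C; TMSCl, −78 °C to rt; aq NaHSO4
Reagents that add atoms: chlorotrimethylsilane, C[Si](C)(C)Cl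
Why: Directed ortho-metalation: after N-silylation in the flask, the carbamate and the benzyloxy group jointly direct lithiation to the carbon between them and TMSCl traps the aryllithium. At −78 °C lithiation at this doubly activated site should outrun α-lithiation of the benzyl ether and the anionic Fries shift, and the N-silyl group is lost in the acidic work-up.

Step 3
Reactants: 6 3-(benzyloxy)-2-(trimethylsilyl)phenyl isopropylcarbamate
Product: 8 3-(benzyloxy)-2-(trimethylsilyl)phenyl trifluoromethanesulfonate, via silyl phenol 7 (not isolated)
Conditions: Et2NH, DBU, MeCN, 40 °C; then PhNTf2, rt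
Reagents that add atoms: N-phenylbis(trifluoromethanesulfonimide), O=S(=O)(N(c1ccccc1)S(=O)(=O)C(F)(F)F)C(F)(F)F
Why: The N–H carbamate is cleaved by E1cB elimination, the isocyanate being scavenged by the amine, and the phenoxide is triflated in the same flask. This is the standard way to ortho-silyl aryl triflates and avoids isolating the silyl phenol.

Step 4
Reactants: 9 4'-(benzyloxy)acetophenone
Product: 10 methyl 3-[4-(benzyloxy)phenyl]-3-oxopropanoate
Conditions: NaH, (MeO)2CO, THF, reflux; aq HCl work-up
Reagents that add atoms: dimethyl carbonate, COC(=O)OC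
Why: Crossed Claisen condensation (C-methoxycarbonylation of the ketone enolate). Only the methyl ketone can enolise, and formation of the stabilised ketoester enolate drives the reaction.

Step 5
Reactants: 8 3-(benzyloxy)-2-(trimethylsilyl)phenyl trifluoromethanesulfonate; 10 methyl 3-[4-(benzyloxy)phenyl]-3-oxopropanoate
Product: 13 methyl 2-{3-(benzyloxy)-2-[4-(benzyloxy)benzoyl]phenyl}acetate, via 3-(benzyloxy)benzyne 11 (not isolated), via cesium benzocyclobutenoxide 12 (not isolated)
Conditions: CsF, MeCN, 80 °C
Reagents that add atoms: none
Why: Fluoride attacks silicon of 8 and the aryl anion expels triflate to give aryne 11, while CsF also turns 10 into its enolate. The enolate adds through carbon to the aryne carbon remote from the benzyloxy group (the future B1), because the C–O bond distorts the aryne and stabilises by induction the negative charge that develops at the adjacent carbon (the future B6). This aryl anion attacks the ketone carbonyl in a 4-exo-trig closure to benzocyclobutenoxide 12, whose strained ring opens at once by retro-aldol-type cleavage of the C(O−)–CH(CO2Me) bond to an ester enolate that is protonated to 13. The net result is insertion of the aryne into the C(=O)–CH2 bond, forming B1–CH2 and B6–C(=O). The closest known reaction type is the acyl-alkylation of arynes by β-ketoesters, which covers aroylacetates and 3-alkoxybenzynes. The four-membered ring is transient, so no ring and no stereocentre remain in 13. The selectivity needed is the orientation of addition to the unsymmetrical aryne, together with C- over O-arylation of the enolate; the 3-benzyloxy group secures the first by polarising the aryne and the soft, stabilised enolate carbon the second. Slow release of the aryne from a small excess of 8 keeps its concentration low relative to the enolate and limits a second arylation of 13.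

Step 6
Reactants: 13 methyl 2-{3-(benzyloxy)-2-[4-(benzyloxy)benzoyl]phenyl}acetate
Product: 14 methyl 2-{3-(benzyloxy)-2-[4-(benzyloxy)benzoyl]-6-bromophenyl}acetate
Conditions: NBS, MeCN, 0 °C to rt, dark
Reagents that add atoms: N-bromosuccinimide, O=C1CCC(=O)N1Br
Why: Electrophilic aromatic bromination with NBS in MeCN is strongly para-selective for alkyl aryl ethers. The free position para to the B5 benzyloxy group is the most electron-rich site, since the ketone is twisted out of conjugation with ring B but deactivates the 4-(benzyloxy)phenyl ring. The polar solvent and exclusion of light suppress radical bromination at the benzylic CH2.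

Step 7
Reactants: 14 methyl 2-{3-(benzyloxy)-2-[4-(benzyloxy)benzoyl]-6-bromophenyl}acetate
Product: 16 methyl 2-{3-(benzyloxy)-2-[4-(benzyloxy)benzyl]-6-bromophenyl}acetate, via benzhydrol 15 (not isolated)
Conditions: Et3SiH, TFA, CH2Cl2, 0 °C to rt
Reagents that add atoms: none
Why: Ionic hydrogenation: the protonated diaryl ketone and then the benzhydryl cation, both stabilised by the para-alkoxyphenyl ring, take up hydride from the silane. The aryl bromide, the ester and the aryl benzyl ethers should tolerate the acid at or below rt. Removing the ketone here keeps it out of the Grignard step and leaves one carbonyl for the final hydrogenation.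

Step 8
Reactants: 16 methyl 2-{3-(benzyloxy)-2-[4-(benzyloxy)benzyl]-6-bromophenyl}acetate; 17 4-(benzyloxy)benzyl chloride
Product: 19 methyl 2-{3-(benzyloxy)-2,6-bis[4-(benzyloxy)benzyl]phenyl}acetate, via 4-(benzyloxy)benzylzinc chloride 18 (not isolated)
Conditions: 17, Zn dust, LiCl, THF, rt; then 16, Pd(OAc)2 (cat.), SPhos, THF, rt to 50 °C
Reagents that add atoms: none
Why: Negishi coupling: LiCl-assisted zinc insertion into the benzylic chloride gives 18, which couples with the mono-ortho-substituted, electron-rich aryl bromide under a palladium/biarylphosphine catalyst. No base is present, so the ester and its acidic CH2 are untouched.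

Step 9
Reactants: 19 methyl 2-{3-(benzyloxy)-2,6-bis[4-(benzyloxy)benzyl]phenyl}acetate
Product: 20 2-{3-(benzyloxy)-2,6-bis[4-(benzyloxy)benzyl]phenyl}-N-methoxy-N-methylacetamide
Conditions: MeNH(OMe)·HCl, AlMe3, CH2Cl2, 0 °C to reflux; aq HCl work-up
Reagents that add atoms: N,O-dimethylhydroxylamine hydrochloride, CNOC.Cl
Why: Weinreb amide formation by aminolysis of the ester with the aluminium amide made in the flask. The reagent is Lewis acidic but not basic, so the benzylic CH2 next to the carbonyl is not enolised and the benzyl ethers are untouched.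

Step 10
Reactants: 21 3-bromo-5-methoxyphenol
Product: 22 1-(benzyloxy)-3-bromo-5-methoxybenzene
Conditions: BnBr, K2CO3, DMF, rt
Reagents that add atoms: benzyl bromide, BrCc1ccccc1
Why: Williamson ether synthesis on a phenoxide; the benzyl ether matches the other three protecting groups, so one final hydrogenolysis releases all phenols.

Step 11
Reactants: 20 2-{3-(benzyloxy)-2,6-bis[4-(benzyloxy)benzyl]phenyl}-N-methoxy-N-methylacetamide; 22 1-(benzyloxy)-3-bromo-5-methoxybenzene
Product: 25 1-[3-(benzyloxy)-5-methoxyphenyl]-2-{3-(benzyloxy)-2,6-bis[4-(benzyloxy)benzyl]phenyl}ethan-1-one, via arylmagnesium bromide 23 (not isolated), via magnesium hemiaminal chelate 24 (not isolated)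
Conditions: 22, Mg turnings, THF, reflux; then 20, THF, −20 to 0 °C; aq HCl work-up
Reagents that add atoms: none
Why: Weinreb ketone synthesis: the aryl Grignard reagent adds once and the magnesium-chelated tetrahedral adduct 24 persists until work-up, so no tertiary alcohol forms. After step 7 the amide is the only electrophilic carbonyl in the molecule.

Step 12
Reactants: 25 1-[3-(benzyloxy)-5-methoxyphenyl]-2-{3-(benzyloxy)-2,6-bis[4-(benzyloxy)benzyl]phenyl}ethan-1-one
Product: 28 2,4-bis(4-hydroxybenzyl)-3-[2-(3-hydroxy-5-methoxyphenyl)ethyl]phenol, via tetraphenol ketone 26 (not isolated), via benzylic alcohol 27 (not isolated)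
Conditions: H2 (1–3 atm), Pd/C (10% palladium on carbon), EtOH/EtOAc, HCl (cat.), rt to 40 °C
Reagents that add atoms: none
Why: Heterogeneous hydrogenolysis: the four aryl benzyl ethers are cleaved and the aryl ketone is taken through the benzylic alcohol to CH2 under acid-promoted palladium catalysis. The methyl ether and the aromatic rings are not attacked at low pressure; the order of the individual hydrogenolyses may differ from the one written.

## Compound list

1 | 3-(benzyloxy)phenol | Oc1cccc(OCc2ccccc2)c1 | starting material
2 | 3-(benzyloxy)phenyl isopropylcarbamate | CC(C)NC(=O)Oc1cccc(OCc2ccccc2)c1 | intermediate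
3 | 3-(benzyloxy)phenyl N-(tert-butyldimethylsilyl)-N-isopropylcarbamate | CC(C)N(C(=O)Oc1cccc(OCc2ccccc2)c1)[Si](C)(C)C(C)(C)C | intermediate (not isolated)
4 | {2-(benzyloxy)-6-[(tert-butyldimethylsilyl)(isopropyl)carbamoyloxy]phenyl}lithium | [Li]c1c(OCc2ccccc2)cccc1OC(=O)N(C(C)C)[Si](C)(C)C(C)(C)C | intermediate (not isolated)
5 | 3-(benzyloxy)-2-(trimethylsilyl)phenyl N-(tert-butyldimethylsilyl)-N-isopropylcarbamate | CC(C)N(C(=O)Oc1cccc(OCc2ccccc2)c1[Si](C)(C)C)[Si](C)(C)C(C)(C)C | intermediate (not isolated)
6 | 3-(benzyloxy)-2-(trimethylsilyl)phenyl isopropylcarbamate | CC(C)NC(=O)Oc1cccc(OCc2ccccc2)c1[Si](C)(C)C | intermediate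
7 | 3-(benzyloxy)-2-(trimethylsilyl)phenol | C[Si](C)(C)c1c(O)cccc1OCc1ccccc1 | intermediate (not isolated)
8 | 3-(benzyloxy)-2-(trimethylsilyl)phenyl trifluoromethanesulfonate | C[Si](C)(C)c1c(OCc2ccccc2)cccc1OS(=O)(=O)C(F)(F)F | intermediate
9 | 4'-(benzyloxy)acetophenone | CC(=O)c1ccc(OCc2ccccc2)cc1 | starting material
10 | methyl 3-[4-(benzyloxy)phenyl]-3-oxopropanoate | COC(=O)CC(=O)c1ccc(OCc2ccccc2)cc1 | intermediate
11 | 3-(benzyloxy)benzyne (3-(benzyloxy)-1,2-didehydrobenzene) | C1#CC(OCc2ccccc2)=CC=C1 | intermediate (not isolated)
12 | cesium alkoxide of methyl 2-(benzyloxy)-8-[4-(benzyloxy)phenyl]-8-hydroxybicyclo[4.2.0]octa-1,3,5-triene-7-carboxylate (racemic, diastereomer mixture) | COC(=O)C1c2cccc(OCc3ccccc3)c2C1([O-])c1ccc(OCc2ccccc2)cc1.[Cs+] | intermediate (not isolated)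
13 | methyl 2-{3-(benzyloxy)-2-[4-(benzyloxy)benzoyl]phenyl}acetate | COC(=O)Cc1cccc(OCc2ccccc2)c1C(=O)c1ccc(OCc2ccccc2)cc1 | intermediate
14 | methyl 2-{3-(benzyloxy)-2-[4-(benzyloxy)benzoyl]-6-bromophenyl}acetate | COC(=O)Cc1c(Br)ccc(OCc2ccccc2)c1C(=O)c1ccc(OCc2ccccc2)cc1 | intermediate
15 | methyl 2-{3-(benzyloxy)-2-[[4-(benzyloxy)phenyl](hydroxy)methyl]-6-bromophenyl}acetate (racemic) | COC(=O)Cc1c(Br)ccc(OCc2ccccc2)c1C(O)c1ccc(OCc2ccccc2)cc1 | intermediate (not isolated)
16 | methyl 2-{3-(benzyloxy)-2-[4-(benzyloxy)benzyl]-6-bromophenyl}acetate | COC(=O)Cc1c(Br)ccc(OCc2ccccc2)c1Cc1ccc(OCc2ccccc2)cc1 | intermediate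
17 | 4-(benzyloxy)benzyl chloride | ClCc1ccc(OCc2ccccc2)cc1 | starting material
18 | 4-(benzyloxy)benzylzinc chloride | Cl[Zn]Cc1ccc(OCc2ccccc2)cc1 | intermediate (not isolated)
19 | methyl 2-{3-(benzyloxy)-2,6-bis[4-(benzyloxy)benzyl]phenyl}acetate | COC(=O)Cc1c(Cc2ccc(OCc3ccccc3)cc2)ccc(OCc2ccccc2)c1Cc1ccc(OCc2ccccc2)cc1 | intermediate
20 | 2-{3-(benzyloxy)-2,6-bis[4-(benzyloxy)benzyl]phenyl}-N-methoxy-N-methylacetamide | CON(C)C(=O)Cc1c(Cc2ccc(OCc3ccccc3)cc2)ccc(OCc2ccccc2)c1Cc1ccc(OCc2ccccc2)cc1 | intermediate
21 | 3-bromo-5-methoxyphenol | COc1cc(O)cc(Br)c1 | starting material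
22 | 1-(benzyloxy)-3-bromo-5-methoxybenzene | COc1cc(Br)cc(OCc2ccccc2)c1 | intermediate
23 | [3-(benzyloxy)-5-methoxyphenyl]magnesium bromide | COc1cc([Mg]Br)cc(OCc2ccccc2)c1 | intermediate (not isolated)
24 | bromomagnesium 1-[3-(benzyloxy)-5-methoxyphenyl]-2-{3-(benzyloxy)-2,6-bis[4-(benzyloxy)benzyl]phenyl}-1-[methoxy(methyl)amino]ethan-1-olate (racemic) | COc1cc(OCc2ccccc2)cc(c1)C(O[Mg]Br)(Cc1c(Cc2ccc(OCc3ccccc3)cc2)ccc(OCc2ccccc2)c1Cc1ccc(OCc2ccccc2)cc1)N(C)OC | intermediate (not isolated)
25 | 1-[3-(benzyloxy)-5-methoxyphenyl]-2-{3-(benzyloxy)-2,6-bis[4-(benzyloxy)benzyl]phenyl}ethan-1-one | COc1cc(OCc2ccccc2)cc(c1)C(=O)Cc1c(Cc2ccc(OCc3ccccc3)cc2)ccc(OCc2ccccc2)c1Cc1ccc(OCc2ccccc2)cc1 | intermediate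
26 | 1-(3-hydroxy-5-methoxyphenyl)-2-[3-hydroxy-2,6-bis(4-hydroxybenzyl)phenyl]ethan-1-one | COc1cc(O)cc(c1)C(=O)Cc1c(Cc2ccc(O)cc2)ccc(O)c1Cc1ccc(O)cc1 | intermediate (not isolated)
27 | 2,4-bis(4-hydroxybenzyl)-3-[2-hydroxy-2-(3-hydroxy-5-methoxyphenyl)ethyl]phenol (racemic) | COc1cc(O)cc(c1)C(O)Cc1c(Cc2ccc(O)cc2)ccc(O)c1Cc1ccc(O)cc1 | intermediate (not isolated)
28 | 2,4-bis(4-hydroxybenzyl)-3-[2-(3-hydroxy-5-methoxyphenyl)ethyl]phenol | COc1cc(O)cc(CCc2c(Cc3ccc(O)cc3)ccc(O)c2Cc2ccc(O)cc2)c1 | target

## Step count and least certain steps

Total: 12 steps. Longest linear sequence: 10 steps (1, 2, 3, 5, 6, 7, 8, 9, 11, 12). Steps 4 and 10 are side branches.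

**Step 5 (key step).** The most likely failure is protonation of the aryl anion before it closes onto the ketone, so that simple α-arylation of the ketoester competes with insertion. The aroyl carbonyl is made less electrophilic by its para-alkoxy donor, which slows the 4-exo closure. A second arylation of the acidic CH2 of the product or erosion of the aryne regiochemistry would also lower the outcome. A fallback without an aryne sets out from carbamate 2 and returns at 13:
- N-silylation and ortho-lithiation as in step 2 (through 3 and 4), then quench of aryllithium 4 with methyl 4-(benzyloxy)benzoate, gives 3-(benzyloxy)-2-[4-(benzyloxy)benzoyl]phenyl N-(tert-butyldimethylsilyl)-N-isopropylcarbamate F1. The hindered ketone should resist a second addition.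
- Acidic work-up converts it into 3-(benzyloxy)-2-[4-(benzyloxy)benzoyl]phenyl isopropylcarbamate F2.
- Et2NH/DBU releases [2-(benzyloxy)-6-hydroxyphenyl][4-(benzyloxy)phenyl]methanone F3, and PhNTf2 gives 3-(benzyloxy)-2-[4-(benzyloxy)benzoyl]phenyl trifluoromethanesulfonate F4.
- Palladium-catalysed coupling of F4 with the Reformatsky reagent BrZnCH2CO2Me (Pd2(dba)3, XPhos, THF) gives 13.

**Step 7.** Three processes can interfere: capture of the benzhydryl cation by the neighbouring ester carbonyl (lactonisation to an isochromanone), partial acidolysis of the aryl benzyl ethers, and slow hydride transfer to a cation shielded by two ortho substituents. The fallback keeps the ketone to the end. It sets out from 14 and returns at 28: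
- Negishi coupling of 14 with 18 as in step 8 gives methyl 2-{3-(benzyloxy)-2-[4-(benzyloxy)benzoyl]-6-[4-(benzyloxy)benzyl]phenyl}acetate F5.
- Aminolysis as in step 9 gives 2-{3-(benzyloxy)-2-[4-(benzyloxy)benzoyl]-6-[4-(benzyloxy)benzyl]phenyl}-N-methoxy-N-methylacetamide F6.
- Addition of 23 at low temperature gives 1-[3-(benzyloxy)-5-methoxyphenyl]-2-{3-(benzyloxy)-2-[4-(benzyloxy)benzoyl]-6-[4-(benzyloxy)benzyl]phenyl}ethan-1-one F7. This relies on the diaryl ketone being shielded on both faces by its two ortho substituents.
- Acid-promoted hydrogenation over Pd/C then removes both carbonyl oxygens and the benzyl groups to give 28.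

**Step 6.** Loss of site selectivity is the concern: bromination ortho to the benzyloxy group (B4), on a benzyl ether ring, or at the CH2 next to the ester. The fallback replaces halogenation by a C–H functionalisation that is para-selective by its mechanism. It sets out from 13 and returns at 19:
- Thianthrenation (thianthrene S-oxide, (CF3CO)2O, HBF4·OEt2, MeCN, 0 °C) gives 5-{4-(benzyloxy)-3-[4-(benzyloxy)benzoyl]-2-(2-methoxy-2-oxoethyl)phenyl}thianthren-5-ium tetrafluoroborate F8.
- Palladium-catalysed Negishi coupling of this sulfonium salt with 18 gives the keto ester F5 described under step 7.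
- Ionic hydrogenation under the conditions of step 7 gives 19.

**Step 11.** The basic Grignard reagent may enolise the arylacetic Weinreb amide, whose CH2 is benzylic and next to the carbonyl, faster than it adds to a carbonyl screened by two ortho benzyl groups; the amide would then be recovered. The fallback is a non-basic acyl cross-coupling. It sets out from 19 and returns at 25:
- Saponification (LiOH, THF/H2O) gives 2-{3-(benzyloxy)-2,6-bis[4-(benzyloxy)benzyl]phenyl}acetic acid F9.
- Thioesterification (EtSH, EDC, DMAP) gives S-ethyl 2-{3-(benzyloxy)-2,6-bis[4-(benzyloxy)benzyl]phenyl}ethanethioate F10.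
- Transmetalation of 23 with ZnCl2 gives [3-(benzyloxy)-5-methoxyphenyl]zinc chloride F11.
- Fukuyama coupling of F10 with F11 (PdCl2(PPh3)2, THF/toluene) gives 25.

**Step 12.** The hydrogenolysis may stop at the benzylic alcohol, because ring A carries only meta oxygens and gives little help to C–O cleavage. Forcing conditions could begin to saturate the phenolic rings. The fallback removes the oxygen by elimination. It sets out from 25 and returns at 28:
- NaBH4 (THF/MeOH) gives racemic 1-[3-(benzyloxy)-5-methoxyphenyl]-2-{3-(benzyloxy)-2,6-bis[4-(benzyloxy)benzyl]phenyl}ethan-1-ol F12.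
- Acid-catalysed dehydration (p-TsOH, toluene, reflux) gives (E)-1-(benzyloxy)-2,4-bis[4-(benzyloxy)benzyl]-3-{2-[3-(benzyloxy)-5-methoxyphenyl]ethenyl}benzene F13.
- Neutral hydrogenation (H2, Pd/C, EtOAc/MeOH) saturates the alkene and cleaves the four benzyl ethers to give 28.

## Further compounds

F1 | step 5 | 3-(benzyloxy)-2-[4-(benzyloxy)benzoyl]phenyl N-(tert-butyldimethylsilyl)-N-isopropylcarbamate | CC(C)N(C(=O)Oc1cccc(OCc2ccccc2)c1C(=O)c1ccc(OCc2ccccc2)cc1)[Si](C)(C)C(C)(C)C
F2 | step 5 | 3-(benzyloxy)-2-[4-(benzyloxy)benzoyl]phenyl isopropylcarbamate | CC(C)NC(=O)Oc1cccc(OCc2ccccc2)c1C(=O)c1ccc(OCc2ccccc2)cc1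
F3 | step 5 | [2-(benzyloxy)-6-hydroxyphenyl][4-(benzyloxy)phenyl]methanone | O=C(c1ccc(OCc2ccccc2)cc1)c1c(O)cccc1OCc1ccccc1
F4 | step 5 | 3-(benzyloxy)-2-[4-(benzyloxy)benzoyl]phenyl trifluoromethanesulfonate | O=C(c1ccc(OCc2ccccc2)cc1)c1c(OCc2ccccc2)cccc1OS(=O)(=O)C(F)(F)F
F5 | step 7 | methyl 2-{3-(benzyloxy)-2-[4-(benzyloxy)benzoyl]-6-[4-(benzyloxy)benzyl]phenyl}acetate | COC(=O)Cc1c(Cc2ccc(OCc3ccccc3)cc2)ccc(OCc2ccccc2)c1C(=O)c1ccc(OCc2ccccc2)cc1
F6 | step 7 | 2-{3-(benzyloxy)-2-[4-(benzyloxy)benzoyl]-6-[4-(benzyloxy)benzyl]phenyl}-N-methoxy-N-methylacetamide | CON(C)C(=O)Cc1c(Cc2ccc(OCc3ccccc3)cc2)ccc(OCc2ccccc2)c1C(=O)c1ccc(OCc2ccccc2)cc1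
F7 | step 7 | 1-[3-(benzyloxy)-5-methoxyphenyl]-2-{3-(benzyloxy)-2-[4-(benzyloxy)benzoyl]-6-[4-(benzyloxy)benzyl]phenyl}ethan-1-one | COc1cc(OCc2ccccc2)cc(c1)C(=O)Cc1c(Cc2ccc(OCc3ccccc3)cc2)ccc(OCc2ccccc2)c1C(=O)c1ccc(OCc2ccccc2)cc1
F8 | step 6 | 5-{4-(benzyloxy)-3-[4-(benzyloxy)benzoyl]-2-(2-methoxy-2-oxoethyl)phenyl}thianthren-5-ium tetrafluoroborate | COC(=O)Cc1c([S+]2c3ccccc3Sc3ccccc32)ccc(OCc2ccccc2)c1C(=O)c1ccc(OCc2ccccc2)cc1.F[B-](F)(F)F
F9 | step 11 | 2-{3-(benzyloxy)-2,6-bis[4-(benzyloxy)benzyl]phenyl}acetic acid | OC(=O)Cc1c(Cc2ccc(OCc3ccccc3)cc2)ccc(OCc2ccccc2)c1Cc1ccc(OCc2ccccc2)cc1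
F10 | step 11 | S-ethyl 2-{3-(benzyloxy)-2,6-bis[4-(benzyloxy)benzyl]phenyl}ethanethioate | CCSC(=O)Cc1c(Cc2ccc(OCc3ccccc3)cc2)ccc(OCc2ccccc2)c1Cc1ccc(OCc2ccccc2)cc1
F11 | step 11 | [3-(benzyloxy)-5-methoxyphenyl]zinc chloride | COc1cc([Zn]Cl)cc(OCc2ccccc2)c1
F12 | step 12 | 1-[3-(benzyloxy)-5-methoxyphenyl]-2-{3-(benzyloxy)-2,6-bis[4-(benzyloxy)benzyl]phenyl}ethan-1-ol (racemic) | COc1cc(OCc2ccccc2)cc(c1)C(O)Cc1c(Cc2ccc(OCc3ccccc3)cc2)ccc(OCc2ccccc2)c1Cc1ccc(OCc2ccccc2)cc1
F13 | step 12 | (E)-1-(benzyloxy)-2,4-bis[4-(benzyloxy)benzyl]-3-{2-[3-(benzyloxy)-5-methoxyphenyl]ethenyl}benzene | COc1cc(OCc2ccccc2)cc(c1)/C=C/c1c(Cc2ccc(OCc3ccccc3)cc2)ccc(OCc2ccccc2)c1Cc1ccc(OCc2ccccc2)cc1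
A1 | alternative 1 | 5-[4-(benzyloxy)benzyl]-3-[3-(benzyloxy)-5-methoxyphenyl]-1-[4-(benzyloxy)phenyl]isochroman-8-ol (racemic, diastereomer mixture) | COc1cc(OCc2ccccc2)cc(c1)C1Cc2c(Cc3ccc(OCc4ccccc4)cc3)ccc(O)c2C(c2ccc(OCc3ccccc3)cc2)O1
A2 | alternative 1 | 4-[4-(benzyloxy)benzyl]-3-{2-[3-(benzyloxy)-5-methoxyphenyl]-2-hydroxyethyl}phenol (racemic) | COc1cc(OCc2ccccc2)cc(c1)C(O)Cc1cc(O)ccc1Cc1ccc(OCc2ccccc2)cc1
A3 | alternative 1 | 4-(benzyloxy)benzaldehyde | O=Cc1ccc(OCc2ccccc2)cc1
A4 | alternative 2 | 3-bromo-2,4-bis[4-(benzyloxy)benzyl]phenyl 2,2-dimethylpropanoate | CC(C)(C)C(=O)Oc1ccc(Cc2ccc(OCc3ccccc3)cc2)c(Br)c1Cc1ccc(OCc2ccccc2)cc1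
A5 | alternative 2 | 3-bromo-2,4-bis(bromomethyl)phenyl 2,2-dimethylpropanoate | CC(C)(C)C(=O)Oc1ccc(CBr)c(Br)c1CBr
A6 | alternative 2 | 4-(benzyloxy)phenylboronic acid | OB(O)c1ccc(OCc2ccccc2)cc1
A7 | alternative 3 | 2-[1-{3-(benzyloxy)-2,6-bis[4-(benzyloxy)benzyl]phenyl}-2-[3-(benzyloxy)-5-methoxyphenyl]ethyl]-4,4,5,5-tetramethyl-1,3,2-dioxaborolane (racemic) | COc1cc(CC(B2OC(C)(C)C(C)(C)O2)c2c(Cc3ccc(OCc4ccccc4)cc3)ccc(OCc3ccccc3)c2Cc2ccc(OCc3ccccc3)cc2)cc(OCc2ccccc2)c1
A8 | alternative 3 | 1-(benzyloxy)-3-bromo-2,4-bis[4-(benzyloxy)benzyl]benzene | Brc1c(Cc2ccc(OCc3ccccc3)cc2)ccc(OCc2ccccc2)c1Cc1ccc(OCc2ccccc2)cc1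
A9 | alternative 3 | 4,4,5,5-tetramethyl-2-vinyl-1,3,2-dioxaborolane | C=CB1OC(C)(C)C(C)(C)O1
A10 | alternative 3 | 3-(benzyloxy)-5-methoxyphenyl trifluoromethanesulfonate | COc1cc(OCc2ccccc2)cc(OS(=O)(=O)C(F)(F)F)c1
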